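**Strategy.** The salicylate ring carries three contiguous substituents: CO2H on C1, OH on C2 and the 12-phenyldodecyl chain on C6. Instead of alkylating or cross-coupling a preformed salicylate, the C1–CO2H and C6–C(sp3) bonds are both made in one operation across the C1≡C6 triple bond of 3-methoxybenzyne. 12-Phenyldodecylmagnesium chloride adds to C6, and the C1 aryl Grignard so formed is carboxylated with CO2. The C2 methoxy group fixes the regiochemistry. The precursor set is three simple pieces: 3-fluoroanisole (aryne source), (12-chlorododecyl)benzene and CO2. One demethylation then completes the target.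

Key step: step 2

Remark on the chemistry: the target has no stereocentre and no stereogenic axis, so it is achiral and the route needs no stereocontrol; the compound drawn is the only stereoisomer.

**Step 1**
Reactants: 1 (6-bromohexyl)benzene; 2 1-bromo-6-chlorohexane
Product: 4 (12-chlorododecyl)benzene, via 6-phenylhexylmagnesium bromide 3 (not isolated)
Conditions: 1, Mg, THF, 40 °C; then added to 2 (1.2 equiv), Li2CuCl4 (3 mol %), THF, −10 °C → rt; aq NH4Cl
Reagents that add atoms: none
Why: Copper-catalysed Kochi-type sp3–sp3 coupling of a primary alkyl Grignard with a primary alkyl bromide, in which C–Br reacts far faster than C–Cl, so the chloride end should survive as the handle for the next Grignard formation.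

**Step 2**
Reactants: 4 (12-chlorododecyl)benzene; 5 3-fluoroanisole
Product: 11 2-methoxy-6-(12-phenyldodecyl)benzoic acid, via 12-phenyldodecylmagnesium chloride 6 (not isolated), via 2-fluoro-6-methoxyphenyllithium 7 (not isolated), via 3-methoxybenzyne 8 (not isolated), via 2-methoxy-6-(12-phenyldodecyl)phenylmagnesium chloride 9 (not isolated), via chloromagnesium 2-methoxy-6-(12-phenyldodecyl)benzoate 10 (not isolated)
Conditions: (a) 4 (1.3 equiv), Mg, I2 (cat.), THF, reflux; (b) 5 (1.05 equiv), n-BuLi (1.0 equiv), THF, −78 °C, 1 h; (c) solution (a) added to (b) at −78 °C, then → rt → 50 °C; (d) CO2 (g), −20 °C → rt; 1 M HCl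
Reagents that add atoms: carbon dioxide, O=C=O
Why: Directed ortho-lithiation of 5 at C2 (flanked by F and OMe) gives 7, which on warming loses LiF to form 3-methoxybenzyne 8; Grignard 6 adds to the aryne carbon remote from OMe (carbomagnesiation), and the aryl Grignard 9 so formed, with magnesium ortho to OMe, is carboxylated by CO2 to 10 and protonated on work-up to 11. The closest known reaction type is the tandem aryne nucleophilic addition–electrophile quench of organolithium and Grignard reagents with 3-alkoxy- and 3-haloarynes. No ring is closed and no stereocentre is formed. The step needs addition at the aryne carbon meta to oxygen; this is secured by the inductively withdrawing OMe, which distorts the aryne so that the distal carbon is the more electrophilic one and which stabilises and chelates the metal at the ortho carbon. It also needs the alkyl nucleophile to outcompete aryl-metal 7 for 8, which the excess and higher nucleophilicity of primary alkyl Grignard 6 and the steric hindrance of 7 and 9 should secure. CO2 is small enough to carboxylate the 2,6-disubstituted aryl Grignard 9, as it does mesityl-type Grignards.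

**Step 3**
Reactants: 11 2-methoxy-6-(12-phenyldodecyl)benzoic acid
Product: 13 2-hydroxy-6-(12-phenyldodecyl)benzoic acid, via 2-bromo-5-(12-phenyldodecyl)-4H-1,3,2-benzodioxaborinin-4-one 12 (not isolated)
Conditions: BBr3 (3 equiv), CH2Cl2, −78 → 0 °C; then H2O, 0 °C
Reagents that add atoms: none
Why: BBr3 demethylation of an aryl methyl ether, in which boron binds the carboxyl and the ortho OMe, bromide displaces the methyl group as MeBr to give a chelate formulated as 12, and aqueous work-up hydrolyses the B–O bonds, while the alkyl chain and both arenes should be inert at or below 0 °C.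

**Compound list**
1 | (6-bromohexyl)benzene | BrCCCCCCc1ccccc1 | starting material
2 | 1-bromo-6-chlorohexane | BrCCCCCCCl | starting material
3 | 6-phenylhexylmagnesium bromide | Br[Mg]CCCCCCc1ccccc1 | intermediate
4 | (12-chlorododecyl)benzene | ClCCCCCCCCCCCCc1ccccc1 | intermediate
5 | 3-fluoroanisole (1-fluoro-3-methoxybenzene) | COc1cccc(F)c1 | starting material
6 | 12-phenyldodecylmagnesium chloride | Cl[Mg]CCCCCCCCCCCCc1ccccc1 | intermediate
7 | 2-fluoro-6-methoxyphenyllithium | [Li]c1c(F)cccc1OC | intermediate
8 | 3-methoxybenzyne (aryne bond between the carbons ortho and meta to OMe) | COC1=CC=CC#C1 | intermediate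
9 | 2-methoxy-6-(12-phenyldodecyl)phenylmagnesium chloride | COc1cccc(CCCCCCCCCCCCc2ccccc2)c1[Mg]Cl | intermediate
10 | chloromagnesium 2-methoxy-6-(12-phenyldodecyl)benzoate | COc1cccc(CCCCCCCCCCCCc2ccccc2)c1C(=O)O[Mg]Cl | intermediate
11 | 2-methoxy-6-(12-phenyldodecyl)benzoic acid | COc1cccc(CCCCCCCCCCCCc2ccccc2)c1C(=O)O | intermediate
12 | 2-bromo-5-(12-phenyldodecyl)-4H-1,3,2-benzodioxaborinin-4-one (cyclic bromoboron salicylate) | O=C1OB(Br)Oc2cccc(CCCCCCCCCCCCc3ccccc3)c12 | intermediate
13 | 2-hydroxy-6-(12-phenyldodecyl)benzoic acid | O=C(O)c1c(O)cccc1CCCCCCCCCCCCc1ccccc1 | target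

**Total step count:** 3
**Longest linear sequence:** 3 steps (1 → 4 → 11 → 13)

**Steps most likely to fail**

Step 2 (key step). The aryne may be consumed by its own aryl-metal precursor (biaryl and oligomer formation) faster than by the alkyl Grignard. The hindered aryl Grignard may also be protonated instead of carboxylated. The surplus of 6 ends as an aliphatic acid, which should be separable from 11 by chromatography. The fallback makes the aryl–alkyl bond by cross-coupling on a ring that already carries both oxygen functions. It sets out from 4, converted to 6 as in step 2. Transmetalation of 6 with ZnCl2 in THF should give 12-phenyldodecylzinc chloride F1. Commercial 5-hydroxy-2,2-dimethyl-4H-1,3-benzodioxin-4-one with Tf2O and pyridine in CH2Cl2 at 0 °C should give 2,2-dimethyl-4-oxo-4H-1,3-benzodioxin-5-yl trifluoromethanesulfonate F2. Negishi coupling of F1 with F2 (Pd(dppf)Cl2, THF, 60 °C) should give 2,2-dimethyl-5-(12-phenyldodecyl)-4H-1,3-benzodioxin-4-one F3. Hydrolysis with KOH in THF/H2O at 60 °C, then HCl, comes back to the route at 13, so step 3 is not needed.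

Step 1. Halide chemoselectivity may be lost (coupling or halogen exchange at the C–Cl end), and Wurtz-type homocoupling of the Grignard may give hydrocarbon and dihalide mixtures that are hard to separate. The fallback builds the chain by acetylide alkylation and sets out from 1. 6-Chlorohex-1-yne with n-BuLi in THF at −78 °C should give (6-chlorohex-1-yn-1-yl)lithium F4. Alkylation of F4 with 1 (THF/DMPU, −78 °C → rt) should give (12-chlorododec-7-yn-1-yl)benzene F5. Hydrogenation (H2 1 atm, Pd/C, EtOAc, rt) comes back to the route at 4.

Step 3. The electron-rich salicylic acid may undergo acid-promoted protodecarboxylation during the Lewis-acid demethylation or its work-up, or the ether cleavage may stay incomplete. The fallback changes the phenol mask so that no ether dealkylation is needed, and keeps the key step. It sets out from 4, converted to 6 as in step 2. 3-Fluorophenol with MOMCl and i-Pr2NEt in CH2Cl2 should give 1-fluoro-3-(methoxymethoxy)benzene F6, which takes the place of 5 in the step 2 protocol. Lithiation should give 2-fluoro-6-(methoxymethoxy)phenyllithium F7, and loss of LiF should give 3-(methoxymethoxy)benzyne F8. Addition of 6 should give 2-(methoxymethoxy)-6-(12-phenyldodecyl)phenylmagnesium chloride F9. CO2 should give chloromagnesium 2-(methoxymethoxy)-6-(12-phenyldodecyl)benzoate F10, and cold acidification to pH 4 should give 2-(methoxymethoxy)-6-(12-phenyldodecyl)benzoic acid F11. Acetal hydrolysis (2 M aq HCl, THF, 40 °C) comes back to the route at 13.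

**Further compounds**
F1 | step 2 | 12-phenyldodecylzinc chloride | Cl[Zn]CCCCCCCCCCCCc1ccccc1
F2 | step 2 | 2,2-dimethyl-4-oxo-4H-1,3-benzodioxin-5-yl trifluoromethanesulfonate | CC1(C)OC(=O)c2c(OS(=O)(=O)C(F)(F)F)cccc2O1
F3 | step 2 | 2,2-dimethyl-5-(12-phenyldodecyl)-4H-1,3-benzodioxin-4-one | CC1(C)OC(=O)c2c(CCCCCCCCCCCCc3ccccc3)cccc2O1
F4 | step 1 | (6-chlorohex-1-yn-1-yl)lithium | [Li]C#CCCCCCl
F5 | step 1 | (12-chlorododec-7-yn-1-yl)benzene | ClCCCCC#CCCCCCCc1ccccc1
F6 | step 3 | 1-fluoro-3-(methoxymethoxy)benzene | COCOc1cccc(F)c1
F7 | step 3 | 2-fluoro-6-(methoxymethoxy)phenyllithium | [Li]c1c(F)cccc1OCOC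
F8 | step 3 | 3-(methoxymethoxy)benzyne | COCOC1=CC=CC#C1
F9 | step 3 | 2-(methoxymethoxy)-6-(12-phenyldodecyl)phenylmagnesium chloride | COCOc1cccc(CCCCCCCCCCCCc2ccccc2)c1[Mg]Cl
F10 | step 3 | chloromagnesium 2-(methoxymethoxy)-6-(12-phenyldodecyl)benzoate | COCOc1cccc(CCCCCCCCCCCCc2ccccc2)c1C(=O)O[Mg]Cl
F11 | step 3 | 2-(methoxymethoxy)-6-(12-phenyldodecyl)benzoic acid | COCOc1cccc(CCCCCCCCCCCCc2ccccc2)c1C(=O)O
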